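## Retrosynthetic overview
1. The target comes from the acetal-protected epoxy-aldehyde (late Fujioka acetal cleavage) after acetylation of the C6/C8 diol.
2. The ring-cis C1–C10 epoxide comes from the cis-1,2-diol by Kolb–Sharpless orthoacetate/chloro-acetate closure, with net retention.
3. The 10-membered carbocycle, C1, C10 and the diol form in one radical step: a Ti(III)/Zn ketyl pinacol coupling of a C1 aldehyde onto a C10 α-acetal ketone. The E-C4=C5 alkene is already in the chain.
4. The keto-aldehyde comes from a 1,3-anti boron aldol of pyruvaldehyde dimethyl acetal (sets C8; C14 is a masked CHO) onto an anti β-silyloxy aldehyde. That aldehyde comes from a proline cross-aldol of isovaleraldehyde with an E-enal (sets C6 and C7). The enal comes from cross-metathesis of acrolein with 4-methylpent-4-en-1-ol.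
5. Only the carbocycle is made by C–C bond formation, in the pinacol step. The epoxide is formed afterwards.

Assumptions:
- The SMILES encodes a ring-cis epoxide (ring bonds C2–C3 and C9–C10 on the same face). I assume the pinacol gives the matching cis-diol, with the required C1/C10 facial pair, as a separable major diastereomer.
- (R)-Proline is assumed to give the required C6/C7 series, by analogy with the (S)-proline anti-aldol series.

## Route

**Step 1**
Reactants: 1 acrolein; 2 4-methylpent-4-en-1-ol
Product: 3 (E)-6-hydroxy-3-methylhex-2-enal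
Conditions: Hoveyda–Grubbs II (5 mol%), CH2Cl2, 40 °C, excess acrolein
Reagents that add atoms: none (ethylene is lost)
Why: Cross-metathesis of an electron-poor type II olefin with a 1,1-disubstituted olefin gives the thermodynamically favoured E-trisubstituted enal, which fixes the E-C4=C5 geometry of the target.

**Step 2**
Reactants: 3 (E)-6-hydroxy-3-methylhex-2-enal; 4 isovaleraldehyde
Product: 5 (2R,3R,4E)-3,8-dihydroxy-2-isopropyl-5-methyloct-4-enal (anti-aldol; C7 = iPr-bearing carbon, C6 = allylic carbinol in target numbering)
Conditions: (R)-proline (20 mol%), DMF, 4 °C, isovaleraldehyde added by syringe pump over 16 h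
Reagents that add atoms: none
Why: Enamine-catalysed cross-aldol of two different aldehydes (Northrup–MacMillan type), with slow addition of the enolisable donor to avoid self-aldol. The Zimmerman–Traxler-like proline transition state gives the anti β-hydroxy aldehyde, which sets C6 and C7.

**Step 3**
Reactants: 5
Product: 6 (2R,3R,4E)-3,8-bis(TBS-oxy)-2-isopropyl-5-methyloct-4-enal (aldehyde free)
Conditions: TBSOTf (2.5 equiv), 2,6-lutidine, CH2Cl2, −78 → 0 °C
Reagents that add atoms: TBSOTf, CC(C)(C)[Si](C)(C)OS(=O)(=O)C(F)(F)F
Why: Silylation removes the retro-aldol and dehydration risk of the β-hydroxy aldehyde and gives the β-silyloxy aldehyde needed for 1,3-induction in step 4. No stereocentre is touched.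

**Step 4**
Reactants: 6; 7 pyruvaldehyde dimethyl acetal (1,1-dimethoxypropan-2-one)
Product: 8 β-hydroxy ketone (MeO)2CH–C(=O)–CH2–CH(OH)–CH(iPr)–CH(OTBS)–CH=C(Me)–(CH2)3–OTBS (C6 and C7 as in 6; C8–OH anti to C6–O and syn to C7–iPr)
Conditions: 7, Cy2BCl, Me2NEt, Et2O, 0 °C (enolisation); then 6, −78 → −20 °C; MeOH, pH 7 buffer, H2O2 workup
Reagents that add atoms: none
Why: The boron enolate forms on the CH3 side because the other α-carbon is a hindered acetal CH. Evans-type boron aldol of methyl ketones with β-alkoxy aldehydes gives the 1,3-anti adduct, and for this anti-α-alkyl-β-silyloxy aldehyde the Felkin preference reinforces it. This sets C8.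

**Step 5**
Reactants: 8
Product: 9 C8-OTBS ether of 8
Conditions: TBSOTf, 2,6-lutidine, CH2Cl2, −78 → 0 °C
Reagents that add atoms: TBSOTf, CC(C)(C)[Si](C)(C)OS(=O)(=O)C(F)(F)F
Why: This protects the β-hydroxy ketone against retro-aldol and elimination under the reductive Ti conditions later. C8 is unchanged.

**Step 6**
Reactants: 9
Product: 10 primary alcohol (C6-OTBS and C8-OTBS intact; acetal intact)
Conditions: PPTS (0.2 equiv), MeOH, 0 → 25 °C
Reagents that add atoms: none
Why: Mild acid methanolysis cleaves the primary TBS ether much faster than the hindered secondary ones. The dimethyl acetal is already a dimethyl acetal in methanol, so it is unchanged.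

**Step 7**
Reactants: 10
Product: 11 keto-aldehyde OHC–(CH2)2–C(Me)=CH–CH(OTBS)–CH(iPr)–CH(OTBS)–CH2–C(=O)–CH(OMe)2
Conditions: Dess–Martin periodinane, NaHCO3, CH2Cl2, 25 °C
Reagents that add atoms: none
Why: Dess–Martin oxidation is mild and non-epimerising. Only the primary alcohol is free; the enolisable ketone and acetal are untouched.

**Step 8**
Reactants: 11
Product: 12 macrocyclic cis-1,2-diol (C1-OH secondary, C10-OH tertiary; TBS ethers and acetal intact)
Conditions: TiCl3, Zn–Cu couple, DME, 0 → 25 °C; substrate added by syringe pump over 12 h (final ≈2 mM); aqueous NaHCO3 workup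
Reagents that add atoms: none (two H added at workup)
Why: Intramolecular cross-pinacol coupling. The more easily reduced aldehyde gives a Ti-bound ketyl radical that adds to the chelated α-acetal ketone, forming the C1–C10 bond and the 10-membered ring, and the Ti pinacolate delivers the cis-diol. Proposed new method: closing a 10-membered, E-alkene-containing ring with two new stereocentres by a low-valent-titanium aldehyde/ketone ketyl coupling; the closest known reactions are McMurry/Ti(III) and SmI2 intramolecular pinacol cyclisations to medium rings. The E-alkene and the anti,syn-stereotriad preorganise the macrocyclic conformer, and high dilution suppresses oligomers. C1 and C10 are set here, cis to each other, and diastereomers are separated.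

**Step 9**
Reactants: 12
Product: 13 ring-cis epoxide (bis-TBS, dimethyl acetal)
Conditions: (i) MeC(OMe)3, PPTS (cat.), CH2Cl2, 25 °C; (ii) TMSCl, 0 °C; (iii) concentrate, then K2CO3, MeOH, 25 °C (one pot; intermediates not isolated)
Reagents that add atoms: none (everything introduced transiently is lost again; net change is loss of H2O)
Why: Kolb–Sharpless diol-to-epoxide conversion. The diol forms a cyclic orthoacetate, and TMSCl converts it to the acetoxonium chloride. Chloride opens this by SN2 at the secondary C1 (inversion), giving the C1-chloride/C10-acetate. K2CO3/MeOH removes the acetate as MeOAc and frees the tertiary C10 alkoxide, which closes in a 3-exo-tet SN2 at C1 (second inversion). C1 is therefore retained overall and C10 is never touched, so the cis-diol becomes the ring-cis epoxide. The added atoms leave as MeOH, TMSOMe, MeOAc and KCl.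

**Step 10**
Reactants: 13
Product: 14 epoxy diol acetal (free C6-OH and C8-OH)
Conditions: TBAF (4 equiv), AcOH (4 equiv), THF, 0 → 25 °C
Reagents that add atoms: none
Why: Buffered fluoride removes both secondary TBS ethers without base-induced epoxide opening or alkoxide attack on the epoxide.

**Step 11**
Reactants: 14
Product: 15 diacetate acetal (C6-OAc and C8-OAc)
Conditions: Ac2O, pyridine, DMAP (cat.), CH2Cl2, 0 → 25 °C
Reagents that add atoms: Ac2O, CC(=O)OC(C)=O
Why: Simple acetylation of the two secondary alcohols, with no effect on the epoxide, alkene or acetal. Configuration is retained.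

**Step 12**
Reactants: 15
Product: 16 target
Conditions: TESOTf (1.5 equiv), 2,4,6-collidine (3 equiv), CH2Cl2, 0 °C; then H2O
Reagents that add atoms: water, O
Why: Fujioka acetal-to-aldehyde cleavage goes through a collidinium intermediate under non-acidic conditions, which is gentle enough for the tertiary α,β-epoxide and the allylic acetate. It unmasks the quaternary epoxy-aldehyde, which cannot epimerise.

## Compound list
1 | acrolein | C=CC=O | starting material
2 | 4-methylpent-4-en-1-ol | C=C(C)CCCO | starting material
3 | (E)-6-hydroxy-3-methylhex-2-enal | O=C/C=C(\C)CCCO | intermediate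
4 | isovaleraldehyde (3-methylbutanal) | CC(C)CC=O | starting material
5 | (2R,3R,4E)-3,8-dihydroxy-2-isopropyl-5-methyloct-4-enal (anti-aldol) | OCCCC(/C)=C/[C@@H](O)[C@@H](C(C)C)C=O | intermediate
6 | bis-TBS ether of 5 | CC(C)(C)[Si](C)(C)OCCCC(/C)=C/[C@@H](O[Si](C)(C)C(C)(C)C)[C@@H](C(C)C)C=O | intermediate
7 | pyruvaldehyde dimethyl acetal (1,1-dimethoxypropan-2-one) | CC(=O)C(OC)OC | starting material
8 | aldol adduct (C8-OH, C10 ketone, C14 acetal) | CC(C)(C)[Si](C)(C)OCCCC(/C)=C/[C@@H](O[Si](C)(C)C(C)(C)C)[C@@H](C(C)C)[C@H](O)CC(=O)C(OC)OC | intermediate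
9 | C8-OTBS ether of 8 | CC(C)(C)[Si](C)(C)OCCCC(/C)=C/[C@@H](O[Si](C)(C)C(C)(C)C)[C@@H](C(C)C)[C@H](O[Si](C)(C)C(C)(C)C)CC(=O)C(OC)OC | intermediate
10 | primary alcohol | OCCCC(/C)=C/[C@@H](O[Si](C)(C)C(C)(C)C)[C@@H](C(C)C)[C@H](O[Si](C)(C)C(C)(C)C)CC(=O)C(OC)OC | intermediate
11 | keto-aldehyde (pinacol substrate) | O=CCCC(/C)=C/[C@@H](O[Si](C)(C)C(C)(C)C)[C@@H](C(C)C)[C@H](O[Si](C)(C)C(C)(C)C)CC(=O)C(OC)OC | intermediate
12 | macrocyclic cis-diol | O[C@@H]1CCC(/C)=C/[C@@H](O[Si](C)(C)C(C)(C)C)[C@@H](C(C)C)[C@H](O[Si](C)(C)C(C)(C)C)C[C@@]1(O)C(OC)OC | intermediate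
13 | epoxide, bis-TBS, acetal | CC(C)(C)[Si](C)(C)O[C@@H]1/C=C(\C)CC[C@H]2O[C@@]2(C(OC)OC)C[C@@H](O[Si](C)(C)C(C)(C)C)[C@@H]1C(C)C | intermediate
14 | epoxy diol acetal | O[C@@H]1/C=C(\C)CC[C@H]2O[C@@]2(C(OC)OC)C[C@@H](O)[C@@H]1C(C)C | intermediate
15 | diacetate acetal | CC(=O)O[C@@H]1/C=C(\C)CC[C@H]2O[C@@]2(C(OC)OC)C[C@@H](OC(C)=O)[C@@H]1C(C)C | intermediate
16 | target | CC(=O)O[C@@H]1/C=C(\C)CC[C@H]2O[C@@]2(C=O)C[C@@H](OC(C)=O)[C@@H]1C(C)C | target

## Totals
Total steps: 12. Longest linear sequence: 12 (1 → 3 → 5 → 6 → 8 → 9 → 10 → 11 → 12 → 13 → 14 → 15 → 16; isovaleraldehyde and pyruvaldehyde acetal join at steps 2 and 4).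

Three steps most likely to fail:
1. **Step 8 (Ti pinacol macrocyclisation).** Risks are low yield, competing 6-exo ketyl–olefin cyclisation, the wrong cis/trans ratio, and the wrong C1/C10 facial pair. Fallback: close the ring by intramolecular Horner–Wadsworth–Emmons instead, using a C10 phosphonoacetate and the C1 aldehyde. That gives the ring-cis (E)-enoate, which is then taken to the epoxy-aldehyde by nucleophilic epoxidation and ester-to-aldehyde adjustment.
2. **Step 2 (proline cross-aldol with a β,β-disubstituted enal and a β-branched donor).** Risks are dienamine side reactions and poor dr or ee. Fallback: Evans syn aldol of N-isovaleryl-4-benzyloxazolidinone with enal 3, then Mitsunobu inversion of the C6 alcohol (p-nitrobenzoic acid) and reductive removal of the auxiliary to give the same aldehyde.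
3. **Step 9 (Kolb–Sharpless closure).** The intermolecular chloride SN2 at C1 is neopentyl-like, next to the quaternary acetal-bearing C10, and TMSCl may touch the acetal. Fallback: change to a single-inversion intramolecular closure. Oxidise the C1 carbinol of 12 (Dess–Martin), reduce the α-ketol with Zn(BH4)2 to the C1 epimer, mesylate C1 (Ms2O, pyridine), and close with t-BuOK. The tertiary alkoxide displaces the mesylate intramolecularly with one inversion, which gives the same ring-cis epoxide.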